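**Assumption:** the target SMILES is read as (1E,6S,10S)-6-hydroxy-8,8-dimethyl-5-methylidene-10-[(3-methylbutanoyl)oxy]cycloundec-1-ene-1-carboxylic acid; compounds 1, 3, 5, 9 and 10 are bought. "C6" and "C10" below are ring positions of the target.

## Retrosynthetic overview

1. Target 14 comes from its tert-butyl ester 13 by acidolysis; the only ring, the 11-membered carbocycle, is closed by ring-closing metathesis of acyclic triene 12 at the C1=C2 enoate.
2. 12 comes from aldehyde 8 and alkenyl bromide 11 by ligand-controlled Ni/Cr alkenylation, which sets the C6 carbinol; 11 comes from 9 and 10.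
3. 8 comes from 7 by aldehyde-selective Wacker oxidation, which makes the C6–O bond.
4. Key step: 7 comes from racemic 4 and anhydride 5 by an enantioconvergent C–O esterification that installs the isovalerate and fixes C10 (acyl C–O bond with retention for one enantiomer, alkyl C–O bond with inversion for the other).
5. Racemic 4 comes from aldehyde 2 and bromide 3 (zinc Barbier); 2 comes from ester 1.

## Route

**Step 1**
Reactants: 1 methyl 3,3-dimethylpent-4-enoate
Product: 2 3,3-dimethylpent-4-enal
Conditions: i-Bu2AlH (1.05 equiv), CH2Cl2, −78 °C; Rochelle salt work-up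
Reagents that add atoms: none
Why: Partial reduction of the ester stops at the aldehyde because the aluminium hemiacetal is stable at −78 °C (i-Bu2AlH ester-to-aldehyde reduction); no stereocentre is involved.

**Step 2**
Reactants: 2 3,3-dimethylpent-4-enal; 3 tert-butyl 2-(bromomethyl)prop-2-enoate
Product: 4 rac-tert-butyl 4-hydroxy-6,6-dimethyl-2-methylideneoct-7-enoate
Conditions: Zn dust, THF/sat. aq NH4Cl (2:1), 0 °C to rt
Reagents that add atoms: none
Why: Zinc Barbier 2-(alkoxycarbonyl)allylation adds the allylzinc chemoselectively to the aldehyde, the tert-butyl ester suppresses lactonisation, and the carbinol is deliberately left racemic because step 3 sets it.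

**Step 3**
Reactants: 4 rac-tert-butyl 4-hydroxy-6,6-dimethyl-2-methylideneoct-7-enoate; 5 3-methylbutanoic anhydride
Product: 7 tert-butyl (4S)-6,6-dimethyl-2-methylidene-4-[(3-methylbutanoyl)oxy]oct-7-enoate, via residual (4R)-alcohol 6 (not isolated)
Conditions: 5 (0.50 equiv), urea-armed HyperBTM-type isothiourea (5 mol %, the enantiomer that acylates the 4S alcohol), i-Pr2NEt (0.5 equiv), toluene, −20 °C; then PPh3 (0.6 equiv), DIAD (0.6 equiv), 0 °C to rt, one pot
Reagents that add atoms: none
Why: Proposed new method: a one-pot enantioconvergent esterification in which a bifunctional isothiourea first acylates only (4S)-4 with retention (the acyl-isothiouronium formed from 5 is the acyl donor and the urea arm hydrogen-bonds the acrylate C=O of the γ-hydroxy-α-methylene ester, docking only the 4S carbinol over the acyl group), and the untouched (4R)-alcohol 6 is then activated as its alkoxyphosphonium salt and displaced in an SN2 reaction by the isovalerate released in the first stage, inverting C4 to the same (4S)-ester, so the stereocentre (C10 of the target) is set entirely by C–O bond formation and all of the acyl donor is used; the closest known reaction types are isothiourea- or amidine-catalysed acylative kinetic resolution of secondary alcohols bearing an adjacent π or carbonyl group (not shown for dialkyl carbinols such as 4) and the lipase resolution/Mitsunobu inversion tandem.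

**Step 4**
Reactants: 7 tert-butyl (4S)-6,6-dimethyl-2-methylidene-4-[(3-methylbutanoyl)oxy]oct-7-enoate
Product: 8 tert-butyl (4S)-6,6-dimethyl-2-methylidene-4-[(3-methylbutanoyl)oxy]-8-oxooctanoate
Conditions: PdCl2(PhCN)2 (12 mol %), CuCl2·2H2O (12 mol %), AgNO2 (6 mol %), O2 (1 atm), t-BuOH/MeNO2 (15:1), rt
Reagents that add atoms: dioxygen, O=O
Why: Nitrite-modified aldehyde-selective Wacker oxidation places oxygen on the terminal carbon because the adjacent quaternary carbon blocks Markovnikov attack and offers no allylic hydrogen for isomerisation, while the electron-poor acrylate and the C4 stereocentre are untouched.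

**Step 5**
Reactants: 9 2,3-dibromoprop-1-ene; 10 allylmagnesium bromide
Product: 11 2-bromohexa-1,5-diene
Conditions: Et2O, 0 °C to rt
Reagents that add atoms: none
Why: The Grignard reagent displaces only the allylic bromide (SN2 and SN2′ give the same product) and leaves the vinylic C–Br bond intact (allyl–allyl coupling).

**Step 6**
Reactants: 8 tert-butyl (4S)-6,6-dimethyl-2-methylidene-4-[(3-methylbutanoyl)oxy]-8-oxooctanoate; 11 2-bromohexa-1,5-diene
Product: 12 tert-butyl (4S,8S)-8-hydroxy-6,6-dimethyl-2,9-dimethylidene-4-[(3-methylbutanoyl)oxy]tridec-12-enoate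
Conditions: CrCl2 (3 equiv), NiCl2 (5 mol %), Kishi-type chiral oxazoline–sulfonamide ligand (3.3 equiv, the enantiomer giving 8S), Et3N (3.3 equiv), THF, rt
Reagents that add atoms: none
Why: Asymmetric Nozaki–Hiyama–Kishi alkenylation: zerovalent nickel inserts into the C–Br bond and passes the alkenyl group to chromium, the alkenylchromium adds only to the aldehyde (esters and acrylate tolerated), and the sulfonamide ligand on chromium selects the aldehyde face to give the 8S carbinol independently of the remote C4 centre.

**Step 7**
Reactants: 12 tert-butyl (4S,8S)-8-hydroxy-6,6-dimethyl-2,9-dimethylidene-4-[(3-methylbutanoyl)oxy]tridec-12-enoate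
Product: 13 tert-butyl (1E,6S,10S)-6-hydroxy-8,8-dimethyl-5-methylidene-10-[(3-methylbutanoyl)oxy]cycloundec-1-ene-1-carboxylate
Conditions: second-generation Hoveyda–Grubbs catalyst (15 mol %, two portions), 1,4-benzoquinone (30 mol %), toluene (1 mM), 90 °C
Reagents that add atoms: none
Why: Ring-closing metathesis starts at the monosubstituted alkene and closes onto the 2-substituted acrylate (the C9 methylidene could only give a cyclobutene), the gem-dimethyl group and three sp2 ring carbons ease the 11-membered ring, and the ring enforces the cis ring olefin, which is the (E)-enoate; both stereocentres are untouched.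

**Step 8**
Reactants: 13 tert-butyl (1E,6S,10S)-6-hydroxy-8,8-dimethyl-5-methylidene-10-[(3-methylbutanoyl)oxy]cycloundec-1-ene-1-carboxylate
Product: 14 (1E,6S,10S)-6-hydroxy-8,8-dimethyl-5-methylidene-10-[(3-methylbutanoyl)oxy]cycloundec-1-ene-1-carboxylic acid
Conditions: TFA/CH2Cl2 (1:4), 0 °C, 1 h; aqueous work-up at pH 3
Reagents that add atoms: none
Why: Acidolysis of the tert-butyl ester (loss of the tert-butyl cation as isobutene) frees the acid while the secondary isovalerate, the enoate geometry and the allylic alcohol survive short cold exposure.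

## Compound list

1 | methyl 3,3-dimethylpent-4-enoate | C=CC(C)(C)CC(=O)OC | starting material
2 | 3,3-dimethylpent-4-enal | C=CC(C)(C)CC=O | intermediate
3 | tert-butyl 2-(bromomethyl)prop-2-enoate | C=C(CBr)C(=O)OC(C)(C)C | starting material
4 | rac-tert-butyl 4-hydroxy-6,6-dimethyl-2-methylideneoct-7-enoate | C=C(C(=O)OC(C)(C)C)CC(O)CC(C)(C)C=C | intermediate
5 | 3-methylbutanoic anhydride (isovaleric anhydride) | CC(C)CC(=O)OC(=O)CC(C)C | starting material
6 | tert-butyl (4R)-4-hydroxy-6,6-dimethyl-2-methylideneoct-7-enoate | C=C(C(=O)OC(C)(C)C)C[C@H](O)CC(C)(C)C=C | intermediate (not isolated)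
7 | tert-butyl (4S)-6,6-dimethyl-2-methylidene-4-[(3-methylbutanoyl)oxy]oct-7-enoate | C=C(C(=O)OC(C)(C)C)C[C@@H](OC(=O)CC(C)C)CC(C)(C)C=C | intermediate
8 | tert-butyl (4S)-6,6-dimethyl-2-methylidene-4-[(3-methylbutanoyl)oxy]-8-oxooctanoate | C=C(C(=O)OC(C)(C)C)C[C@@H](OC(=O)CC(C)C)CC(C)(C)CC=O | intermediate
9 | 2,3-dibromoprop-1-ene | C=C(Br)CBr | starting material
10 | allylmagnesium bromide | C=CC[Mg]Br | starting material
11 | 2-bromohexa-1,5-diene | C=C(Br)CCC=C | intermediate
12 | tert-butyl (4S,8S)-8-hydroxy-6,6-dimethyl-2,9-dimethylidene-4-[(3-methylbutanoyl)oxy]tridec-12-enoate | C=C(C(=O)OC(C)(C)C)C[C@@H](OC(=O)CC(C)C)CC(C)(C)C[C@H](O)C(=C)CCC=C | intermediate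
13 | tert-butyl (1E,6S,10S)-6-hydroxy-8,8-dimethyl-5-methylidene-10-[(3-methylbutanoyl)oxy]cycloundec-1-ene-1-carboxylate | C=C1CC/C=C(/C(=O)OC(C)(C)C)C[C@@H](OC(=O)CC(C)C)CC(C)(C)C[C@@H]1O | intermediate
14 | (1E,6S,10S)-6-hydroxy-8,8-dimethyl-5-methylidene-10-[(3-methylbutanoyl)oxy]cycloundec-1-ene-1-carboxylic acid | C=C1CC/C=C(/C(=O)O)C[C@@H](OC(=O)CC(C)C)CC(C)(C)C[C@@H]1O | target

## Step count and risks

Total steps: 8. Longest linear sequence: 7 steps (1 → 2 → 4 → 7 → 8 → 12 → 13 → 14; step 5 is the side branch to 11).

**Step 3 (proposed new method).** The selectivity factor of an acyl-transfer catalyst for a carbinol with no adjacent π group may be too low, and the Mitsunobu stage can eliminate towards the 2-alkoxycarbonyl-1,3-diene. Any (4R)-7 that forms is removed as a diastereomer after step 6, but a poor resolution would cost too much material. The fallback uses known chemistry and sets the centre in the C–C step instead. It sets out from aldehyde 2 (with bromide 3): chromium-catalysed asymmetric 2-(alkoxycarbonyl)allylation (CrCl2 10 mol %, chiral carbazole bis(oxazoline) ligand, Mn, Cp2ZrCl2, THF, aqueous work-up) gives tert-butyl (4S)-4-hydroxy-6,6-dimethyl-2-methylideneoct-7-enoate F1, which is esterified conventionally with anhydride 5 (DMAP, Et3N, CH2Cl2). It comes back to the route at 7.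

**Step 6.** The 2-bromoalkene may react sluggishly under Ni/Cr conditions and ligand control at C8 may be incomplete. The fallback separates bond formation from stereocontrol. It sets out from aldehyde 8 (with 11): a ligand-free Ni/Cr coupling in DMF (CrCl2, NiCl2 cat.) gives tert-butyl (4S,8RS)-8-hydroxy-6,6-dimethyl-2,9-dimethylidene-4-[(3-methylbutanoyl)oxy]tridec-12-enoate F2 as an epimer mixture. Dess–Martin periodinane oxidises the allylic alcohol to the enone tert-butyl (4S)-6,6-dimethyl-2,9-dimethylidene-4-[(3-methylbutanoyl)oxy]-8-oxotridec-12-enoate F3. Reduction with the (R)-Me-CBS oxazaborolidine and catecholborane (toluene, −78 °C; the alkenyl group acts as the large substituent) then gives the 8S alcohol. It comes back to the route at 12.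

**Step 7.** Closing an 11-membered carbocycle on a trisubstituted, electron-poor alkene may lose to oligomerisation or to ruthenium hydride isomerisation of the allylic alcohol. The fallback swaps the order of the two C–C events, so the ring is closed by chromium-templated carbonyl addition instead. It sets out from aldehyde 8: cross-metathesis with an excess of 11 (second-generation Hoveyda–Grubbs catalyst, CH2Cl2, 40 °C; the bromoalkene is inert) gives tert-butyl (2E)-6-bromo-2-[(2S)-4,4-dimethyl-2-[(3-methylbutanoyl)oxy]-6-oxohexyl]hepta-2,6-dienoate F4. An intramolecular asymmetric Nozaki–Hiyama–Kishi reaction at high dilution (CrCl2, NiCl2 cat., the same chiral sulfonamide ligand, Et3N, THF) then forms the ring and the C6 carbinol together. It bypasses 12 and comes back to the route at 13.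

## Further compounds

F1 | step 3 | tert-butyl (4S)-4-hydroxy-6,6-dimethyl-2-methylideneoct-7-enoate | C=C(C(=O)OC(C)(C)C)C[C@@H](O)CC(C)(C)C=C
F2 | step 6 | tert-butyl (4S,8RS)-8-hydroxy-6,6-dimethyl-2,9-dimethylidene-4-[(3-methylbutanoyl)oxy]tridec-12-enoate | C=C(C(=O)OC(C)(C)C)C[C@@H](OC(=O)CC(C)C)CC(C)(C)CC(O)C(=C)CCC=C
F3 | step 6 | tert-butyl (4S)-6,6-dimethyl-2,9-dimethylidene-4-[(3-methylbutanoyl)oxy]-8-oxotridec-12-enoate | C=C(C(=O)OC(C)(C)C)C[C@@H](OC(=O)CC(C)C)CC(C)(C)CC(=O)C(=C)CCC=C
F4 | step 7 | tert-butyl (2E)-6-bromo-2-[(2S)-4,4-dimethyl-2-[(3-methylbutanoyl)oxy]-6-oxohexyl]hepta-2,6-dienoate | C=C(Br)CC/C=C(/C(=O)OC(C)(C)C)C[C@@H](OC(=O)CC(C)C)CC(C)(C)CC=O
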